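**Assumption:** the target has no stereocenters, so it is achiral and there is no configuration to set. I also assume 4-hydroxy-5,6-dimethyl-2H-pyran-2-one (4) is commercially available.

## Retrosynthetic overview
- The target is a 3,4-dimethoxy-5,6-dialkyl-2-pyranone. The C6 decyl chain comes from lateral (vinylogous) deprotonation of a 6-methyl group followed by alkylation with I(CH2)9SMe. The ring is not built; it is bought as 4-hydroxy-5,6-dimethyl-2-pyranone (4).
- The 3-OMe comes from 3-diazo-pyran-2,4-dione (5) by Rh(II) carbenoid O–H insertion with MeOH. The 4-OMe comes from methylation of the resulting enol.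
- The sulfide is added last, as part of the alkyl iodide, because a thioether would intercept the Rh carbenoid.
- I(CH2)9SMe is made from 1,9-dibromononane by thiolation and then Finkelstein exchange.

## Route

**Step 1**
Reactants: 1 (1,9-dibromononane)
Product: 2 (1-bromo-9-(methylthio)nonane)
Conditions: NaSMe (1 equiv relative to 3 equiv of 1), DMF, 0 °C to rt
Reagents that add atoms: sodium thiomethoxide, [Na+].[S-]C
Why: SN2 displacement of one primary bromide by thiolate. Using an excess of the dibromide suppresses bis-substitution, and the unreacted 1 is recovered.

**Step 2**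
Reactants: 2
Product: 3 (1-iodo-9-(methylthio)nonane)
Conditions: NaI, acetone, reflux
Reagents that add atoms: sodium iodide, [Na+].[I-]
Why: Finkelstein halide exchange, driven by NaBr precipitating. The iodide is the more reactive electrophile for the later lateral alkylation, and the thioether is unaffected.

**Step 3**
Reactants: 4 (4-hydroxy-5,6-dimethyl-2H-pyran-2-one)
Product: 5 (3-diazo-5,6-dimethyl-2H-pyran-2,4(3H)-dione)
Conditions: p-ABSA, Et3N, MeCN, 0 °C to rt
Reagents that add atoms: p-acetamidobenzenesulfonyl azide, CC(=O)Nc1ccc(cc1)S(=O)(=O)N=[N+]=[N-] (transfers N2)
Why: Regitz diazo transfer onto the acidic C3 between the two carbonyls of the vinylogous acid. No stereocenter is formed.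

**Step 4**
Reactants: 5
Product: 6 (4-hydroxy-3-methoxy-5,6-dimethyl-2H-pyran-2-one)
Conditions: Rh2(OAc)4 (1 mol%), MeOH (10 equiv), CH2Cl2, rt to 40 °C
Reagents that add atoms: methanol, CO
Why: Rh(II) carbenoid O–H insertion into MeOH installs C3–OMe, and the product exists as the 4-hydroxy enol tautomer. No sulfide is present at this stage to poison the catalyst or form a sulfonium ylide.

**Step 5**
Reactants: 6
Product: 7 (3,4-dimethoxy-5,6-dimethyl-2H-pyran-2-one)
Conditions: TMSCHN2 (1.5 equiv), MeOH/PhMe, 0 °C to rt
Reagents that add atoms: trimethylsilyldiazomethane, C[Si](C)(C)C=[N+]=[N-] (supplies the methyl group)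
Why: The enol is strongly acidic (pKa about 5), so diazoalkane O-methylation is clean. C3 is already substituted, so no C-methylation can compete.

**Step 6**
Reactants: 7 and 3
Product: 8 (target)
Conditions: LDA (1.1 equiv), THF, −78 °C, 30 min; then 3 (1.2 equiv), DMPU, −78 °C to rt
Reagents that add atoms: none
Why: LDA removes a proton only from the 6-CH3, giving the extended dienolate conjugated to C2=O. The 5-CH3 is cross-conjugated and cannot be deprotonated this way, and C3 is blocked. The dienolate is alkylated at the CH2 terminus (lateral alkylation), and the thioether survives the organolithium conditions.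

**Checks**
- **Structure:** the target has a 2-pyranone ring, 3-OMe, 4-OMe, 5-Me, and a C6 chain of ten CH2 groups ending in SMe. Step 6 converts the 6-CH3 into a CH2 and adds (CH2)9SMe, giving (CH2)10SMe, which matches the SMILES.
- **Atom accounting:** each product follows from its reactants in every step (Step 6: 7 + 3 − HI gives 8).
- **Functional groups:** the thioether is introduced only in Steps 1 and 6, where it is compatible, and the Rh and diazo steps come before it is attached.
- **Stereochemistry:** there are no stereocenters in the target or in any intermediate.

## Compound list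
1 | 1,9-dibromononane | BrCCCCCCCCCBr | starting material
2 | 1-bromo-9-(methylthio)nonane | CSCCCCCCCCCBr | intermediate
3 | 1-iodo-9-(methylthio)nonane | CSCCCCCCCCCI | intermediate
4 | 4-hydroxy-5,6-dimethyl-2H-pyran-2-one | Cc1oc(=O)cc(O)c1C | starting material
5 | 3-diazo-5,6-dimethyl-2H-pyran-2,4(3H)-dione | CC1=C(C)C(=O)C(=[N+]=[N-])C(=O)O1 | intermediate
6 | 4-hydroxy-3-methoxy-5,6-dimethyl-2H-pyran-2-one | Cc1oc(=O)c(OC)c(O)c1C | intermediate
7 | 3,4-dimethoxy-5,6-dimethyl-2H-pyran-2-one | Cc1oc(=O)c(OC)c(OC)c1C | intermediate
8 | 3,4-dimethoxy-5-methyl-6-(10-(methylthio)decyl)-2H-pyran-2-one (CID52952639) | COc1c(C)c(CCCCCCCCCCSC)oc(=O)c1OC | target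

## Totals
- Total steps: 6
- Longest linear sequence: 4 steps (4 → 5 → 6 → 7 → 8). The side-chain branch is 1 → 2 → 3, then the coupling in Step 6.

## Three steps most likely to fail
1. **Step 6 (lateral alkylation).** Risks are dialkylation, low conversion with a long-chain iodide, and attack of LDA on the lactone.
   - Fallback: use a different bond construction. Lithiate 7 and add 9-bromononanal (OHC(CH2)8Br) in an aldol reaction. Dehydrate (MsCl/Et3N, then DBU), hydrogenate the alkene (H2, Pd/C) while the chain is still sulfur-free, and finish with NaSMe displacement of the terminal bromide.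
2. **Step 4 (Rh carbenoid O–H insertion).** Risks are dimerization or Wolff rearrangement of the cyclic diazo-dione, and ring opening by MeOH.
   - Fallback: build the 3-methoxy-4-hydroxy core directly. O-acylate methyl 2-methylacetoacetate with methoxyacetyl chloride to give the enol ester, then run a base-mediated Dieckmann cyclization (t-BuOK, THF) to give 6. This route depends on the Z enol ester geometry.
3. **Step 3 (diazo transfer).** The sulfonyl azide or the diazo-dione may be problematic, and the diazo-dione may be unstable.
   - Fallback: skip the diazo route. Hydroxylate C3 of 4 with Davis oxaziridine on its sodium enolate, then bis-methylate with Me2SO4/K2CO3 to reach 7. This is safe because the substrate has no sulfide at that stage.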